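**The split.** The ratio of target to isomer of the product in the west run read 0.831 at 2.00 h and 0.801 at 25.0 h. I asked what that ratio is worth for this same flask.

| flask | substrate | remark | time |
|---|---|---|---|
| west | 1.5 M | the very flask that is asked about, followed so far |  |
| north-east | 2.2 M | run made earlier |  |
| flask | 1.5 M |  | 2.5 d |

| run | time / h | target / % | isomer of the product / % |
|---|---|---|---|
| west | 2.00 | 34.3 | 41.3 |
| west | 4.00 | 40.9 | 50.9 |
| west | 6.00 | 43.0 | 51.6 |
| west | 12.0 | 43.5 | 53.4 |
| west | 25.0 | 42.6 | 53.2 |
| north-east | 2.00 | 32.1 | 40.7 |
| north-east | 4.00 | 40.7 | 51.4 |
| north-east | 6.00 | 41.2 | 51.1 |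
| north-east | 12.0 | 41.8 | 52.8 |
| north-east | 25.0 | 40.8 | 54.9 |

(readings scatter by 1 percentage point)

* ratio of target to isomer of the product at 4.0 min
* ratio of target to isomer of the product at 2.0 h
* ratio of target to isomer of the product at 2.5 d
* which of target and isomer of the product there is more of at 2.5 d

**The clock.** In the west run, 24.4% of the charge was not found in either product at 2.00 h. Taking first order, I read a half-life of c(substrate) of about 0.983 h. The time 2.5 d is 61.0 such half-lives, so I took the late west readings as the end state.

**The bracket.** The highest west ratio, 0.833, gave me a rough upper edge, and the lowest, 0.801, a rough lower edge; both were scattered readings. To tighten them, I summed the west readings: target 204%, isomer of the product 250%. Their quotient is the split, the selectivity as read from the west readings, 0.816. The scatter of the readings gives it a standard deviation of 0.0115, so my bracket ran from 0.804 to 0.827. I saw no trend beyond scatter, so I took the products as forming side by side and carried the split to all the asked times. It stood below parity, so I put the isomer of the product ahead.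

**The forecast.** The forecast gave 0.81, 0.81 and 0.79 for 4.0 min, 2.0 h and 2.5 d, “with the isomer still ahead”, and its last value lay below my bracket.

**The result.** At those times the flask gave 0.841, 0.819 and 0.812, with 53.4% isomer of the product against 43.3% target at 2.5 d. The first ratio stood above my bracket.

    substrate → target (k = 0.460 h⁻¹)
    other conformer → isomer of the product (k = 1.30 h⁻¹)
    substrate + target → side product (k = 0.0510 M⁻¹ h⁻¹)
    substrate ⇌ other conformer, settled at all times (K = 0.420)

At 25.0 d the flask still held 43.3% target and 53.4% isomer of the product. A neighbour charged with 0.38 M of substrate ended with 54.0% isomer of the product at 2.50 d. The split turned that into 44.1% target, and the neighbour held 45.1%.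

The numbers in the tables come from a simulation for an exercise; noise was put on by code.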